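The butanolide is cut at C2–C3 and at O1–C5, so its O1–C2(=O) unit is carbon dioxide. Two features are exploited. The vinyl H of the E-alkylidene on C3 lies cis to the carbonyl, which is the mark of a syn H/CO2 addition to an alkyne. C5 bears a 2-methylprop-1-enyl group, so it is the secondary end of a dimethylallyl cation. The precursor is a 2-alkynyl-5,5-dimethyl-2,5-dihydrofuran whose ring oxygen is the future C4 hydroxyl and whose tertiary allylic C–O bond hides that cation. Copper hydride, CO2 and then acid convert it, with both esters in place, into the target in the last step.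

Key step: step 7

Assumption: the catalyst enantiomers in steps 3 and 6 are assigned by analogy with simple enals, and the mirror-image catalyst would be taken if the sense of induction proved opposite; 2, 6 and 10 are bought.

Step 1
Reactants: 1 nerol; 2 angelic acid
Product: 3 neryl angelate
Conditions: PPh3, DIAD, THF, 0 °C to rt
Reagents that add atoms: none
Why: Mitsunobu esterification activates the primary allylic alcohol and not the acid, so no acyl-activated angelate that could isomerise to the tiglate is formed and both Z alkenes are kept.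

Step 2
Reactants: 3 neryl angelate
Product: 5 (2Z,6E)-3,7-dimethyl-8-oxoocta-2,6-dienyl angelate, via allylic alcohol 4 (not isolated)
Conditions: SeO2 (0.3 equiv), t-BuOOH, salicylic acid (cat.), CH2Cl2, 0 °C to rt; then MnO2, CH2Cl2, rt
Reagents that add atoms: tert-butyl hydroperoxide CC(C)(C)OO
Why: The SeO2 allylic oxidation (Riley oxidation, ene reaction then 2,3-sigmatropic shift) attacks the E-methyl of the terminal, most electron-rich trisubstituted alkene, which fixes the 6E geometry, and MnO2 takes the allylic alcohol on to the enal without touching the esters.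

Step 3
Reactants: 5 (2Z,6E)-3,7-dimethyl-8-oxoocta-2,6-dienyl angelate; 6 allenylboronic acid pinacol ester
Product: 8 (2Z,6E,8S)-8-hydroxy-3,7-dimethylundeca-2,6-dien-10-ynyl angelate, via borate ester 7 (not isolated)
Conditions: (S)-TRIP (3,3'-bis(2,4,6-triisopropylphenyl)-BINOL hydrogen phosphate, 10 mol%), 4 Å MS, toluene, −20 °C; aqueous work-up
Reagents that add atoms: none
Why: Chiral phosphoric acid-catalysed asymmetric propargylation: the acid binds the boronate oxygen in a closed six-membered SE2' transition state, so the allenyl group is transferred with transposition to give only the homopropargylic alcohol, and the 3,3'-aryl pocket of the S catalyst shields one aldehyde face and sets 8S.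

Step 4
Reactants: 8 (2Z,6E,8S)-8-hydroxy-3,7-dimethylundeca-2,6-dien-10-ynyl angelate
Product: 9 (2Z,6E,8S)-8-acetoxy-3,7-dimethylundeca-2,6-dien-10-ynyl angelate
Conditions: Ac2O, pyridine, DMAP (cat.), CH2Cl2, 0 °C to rt
Reagents that add atoms: acetic anhydride CC(=O)OC(C)=O
Why: DMAP-catalysed acylation of the only free hydroxyl, without change at C8 and without effect on the angelate, which is not acyl-activated.

Step 5
Reactants: 10 5,5-dimethylfuran-2(5H)-one
Product: 11 5,5-dimethyl-2,5-dihydrofuran-2-ol
Conditions: DIBAL-H (1.05 equiv), CH2Cl2, −78 °C; Rochelle salt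
Reagents that add atoms: none
Why: Partial DIBAL-H reduction of a lactone: the tetrahedral aluminium alkoxide is stable at −78 °C and collapses only on work-up, hydride adds 1,2, and the anomeric centre formed is of no consequence because it is lost in step 6.

Step 6
Reactants: 9 (2Z,6E,8S)-8-acetoxy-3,7-dimethylundeca-2,6-dien-10-ynyl angelate; 11 5,5-dimethyl-2,5-dihydrofuran-2-ol
Product: 13 (2Z,6E,8S)-8-acetoxy-11-[(2R)-5,5-dimethyl-2,5-dihydrofuran-2-yl]-3,7-dimethylundeca-2,6-dien-10-ynyl angelate, via Z-enediol 12 (not isolated)
Conditions: Me2Zn (3 equiv), (S,S)-ProPhenol (20 mol%), Ph3PO (40 mol%), toluene, 0 °C to rt; NH4Cl work-up; then camphorsulfonic acid (5 mol%), CH2Cl2, 0 °C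
Reagents that add atoms: none
Why: Dinuclear zinc ProPhenol-catalysed asymmetric alkynylation of an unsaturated aldehyde, here the open Z-4-hydroxy-enal form of lactol 11 held as its zinc alkoxide, sets 12R through the chiral ligand pocket, and the acid-catalysed cyclodehydration that follows ionises only the tertiary allylic alcohol, so the carbinol oxygen closes the dihydrofuran while its own C–O bond, and thus the stereocentre, is untouched.

Step 7
Reactants: 13 (2Z,6E,8S)-8-acetoxy-11-[(2R)-5,5-dimethyl-2,5-dihydrofuran-2-yl]-3,7-dimethylundeca-2,6-dien-10-ynyl angelate; 14 carbon dioxide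
Product: 17 CNP0201198.1, via silyl ester 15 (not isolated), via carboxylic acid 16 (not isolated)
Conditions: (IMes)CuF (5 mol%, IMes = 1,3-dimesitylimidazol-2-ylidene), HSi(OEt)3 (2 equiv), CO2 (1 atm), 1,4-dioxane, 65 °C; then H2O, TsOH·H2O (0.3 equiv), CH2Cl2, 0 °C
Reagents that add atoms: carbon dioxide (14) O=C=O
Why: Proposed new method: copper hydride made from (IMes)CuF and the silane should add syn to the alkyne with copper on the carbon next to the polar propargylic C–O bond and hydride on the distal carbon, the alkenylcopper inserts CO2 with retention (C2–C3 bond, vinyl H cis to the carboxyl, hence E) and the silane releases silyl ester 15 and copper hydride. The closest known reaction types are the copper-catalysed hydrocarboxylation of internal alkynes with CO2 and hydrosilanes, the proximal placing of copper in copper hydride additions to propargylic ethers and the capture of dimethylallyl cations by carboxylic acids; their union on a dialkyl alkyne and a dihydrofuran is new. Wet acid then frees acid 16 and ionises the tertiary allylic C–O bond of the dihydrofuran, which uncovers the C4 hydroxyl and a Z-configured dimethylallyl cation, and the carboxyl oxygen closes the butanolide by 5-exo-trig attack on its secondary end C5 (O1–C5 bond). C4 comes unchanged from 13, and C5 is controlled by allylic 1,3-strain in the Z cation: H4 must lie in the allyl plane towards the inner methyl group, so the carboxyl on C3 reaches C5 on the face away from the C4 oxygen, which gives the trans (4S,5R) ring and also keeps H4 out of alignment for a hydride shift. Needed selectivities are alkyne over enoate in the hydride step (the angelate is an alpha,beta-disubstituted acrylate like the products that persist in such hydrocarboxylations, the alkylidene lactone appears only after the hydride is quenched, and a ring ether is a poor leaving group for beta-elimination from the alkenylcopper) and tertiary ether over the primary neryl ester and the secondary acetate in the ionisation. Attack at the tertiary end or return of the C4 hydroxyl only gives tertiary allylic C–O bonds that re-ionise, so the secondary lactone C–O bond is the sink.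

Compound list
1 | nerol, (2Z)-3,7-dimethylocta-2,6-dien-1-ol | OC/C=C(/C)CCC=C(C)C | starting material
2 | angelic acid, (2Z)-2-methylbut-2-enoic acid | C/C=C(/C)C(=O)O | starting material
3 | neryl angelate, (2Z)-3,7-dimethylocta-2,6-dienyl (2Z)-2-methylbut-2-enoate | C/C=C(/C)C(=O)OC/C=C(/C)CCC=C(C)C | intermediate
4 | (2Z,6E)-8-hydroxy-3,7-dimethylocta-2,6-dienyl angelate | C/C=C(/C)C(=O)OC/C=C(/C)CC/C=C(\C)CO | intermediate
5 | (2Z,6E)-3,7-dimethyl-8-oxoocta-2,6-dienyl angelate | C/C=C(/C)C(=O)OC/C=C(/C)CC/C=C(\C)C=O | intermediate
6 | allenylboronic acid pinacol ester, 4,4,5,5-tetramethyl-2-(propa-1,2-dienyl)-1,3,2-dioxaborolane | C=C=CB1OC(C)(C)C(C)(C)O1 | starting material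
7 | pinacol borate ester of alcohol 8 (8S, oxygen bound to boron) | C/C=C(/C)C(=O)OC/C=C(/C)CC/C=C(\C)[C@H](CC#C)OB1OC(C)(C)C(C)(C)O1 | intermediate
8 | (2Z,6E,8S)-8-hydroxy-3,7-dimethylundeca-2,6-dien-10-ynyl angelate | C/C=C(/C)C(=O)OC/C=C(/C)CC/C=C(\C)[C@H](CC#C)O | intermediate
9 | (2Z,6E,8S)-8-acetoxy-3,7-dimethylundeca-2,6-dien-10-ynyl angelate | C/C=C(/C)C(=O)OC/C=C(/C)CC/C=C(\C)[C@H](CC#C)OC(C)=O | intermediate
10 | 5,5-dimethylfuran-2(5H)-one | CC1(C)OC(=O)C=C1 | starting material
11 | 5,5-dimethyl-2,5-dihydrofuran-2-ol (lactol, both anomers) | CC1(C)OC(O)C=C1 | intermediate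
12 | (2Z,6E,8S,12R,13Z)-8-acetoxy-12,15-dihydroxy-3,7,15-trimethylhexadeca-2,6,13-trien-10-ynyl angelate | C/C=C(/C)C(=O)OC/C=C(/C)CC/C=C(\C)[C@H](CC#C[C@H](O)/C=C\C(C)(C)O)OC(C)=O | intermediate
13 | (2Z,6E,8S)-8-acetoxy-11-[(2R)-5,5-dimethyl-2,5-dihydrofuran-2-yl]-3,7-dimethylundeca-2,6-dien-10-ynyl angelate | C/C=C(/C)C(=O)OC/C=C(/C)CC/C=C(\C)[C@H](CC#C[C@H]1C=CC(C)(C)O1)OC(C)=O | intermediate
14 | carbon dioxide | O=C=O | starting material
15 | triethoxysilyl ester of acid 16 (2E, vinyl H cis to the ester carbonyl) | C/C=C(/C)C(=O)OC/C=C(/C)CC/C=C(\C)[C@H](C/C=C(/C(=O)O[Si](OCC)(OCC)OCC)[C@H]1C=CC(C)(C)O1)OC(C)=O | intermediate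
16 | (2E,5S,6E,10Z)-5-acetoxy-12-(angeloyloxy)-2-[(2R)-5,5-dimethyl-2,5-dihydrofuran-2-yl]-6,10-dimethyldodeca-2,6,10-trienoic acid | C/C=C(/C)C(=O)OC/C=C(/C)CC/C=C(\C)[C@H](C/C=C(/C(=O)O)[C@H]1C=CC(C)(C)O1)OC(C)=O | intermediate
17 | CNP0201198.1, (2Z,6E,8S)-8-acetoxy-10-[(3E,4S,5R)-4-hydroxy-5-(2-methylprop-1-enyl)-2-oxooxolan-3-ylidene]-3,7-dimethyldeca-2,6-dienyl angelate | C/C=C(/C)C(=O)OC/C=C(/C)CC/C=C(\C)[C@H](C/C=C1/C(=O)O[C@H](C=C(C)C)[C@H]1O)OC(C)=O | target

Total steps: 7. Longest linear sequence: 6 steps (1, 2, 3, 4, 6, 7).

Steps most likely to fail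

Step 7.
- **What may go wrong:** hydrocupration of the dialkyl alkyne may be too slow at a temperature where CO2 still inserts. The alkenylcopper may lose the ring alkoxide and open the dihydrofuran. The hydride may reduce the angelate in a conjugate sense. The cation may close with poor facial selectivity.
- **Fallback with known chemistry:** it sets out from 13. A copper-catalysed directed hydroboration with pinacolborane (CuCl, a xanthene bisphosphine, NaOtBu, toluene, rt) places boron by syn addition on the same proximal carbon. This gives the isolable alkenyl pinacolboronate F1. Copper-catalysed carboxylation of this boronate (CuI, a bis(oxazoline), CsF, CO2 1 atm, DMF) and acidification give acid 16. There the route is rejoined, and the same acid treatment leads to 17.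

Step 6.
- **What may go wrong:** enantioselectivity may erode because the lactol offers little open enal and its extra zinc alkoxide disturbs the catalyst. The doubly activated secondary carbinol may also ionise in part during the cyclodehydration.
- **Fallback:** it sets out from 11, which is acetylated (Ac2O, pyridine) to the anomeric acetate F2. A Lewis acid ionises it to the cyclic allylic oxocarbenium ion. This ion is alkynylated with 9 under chiral copper bis(oxazoline) catalysis (Cu(MeCN)4PF6, ligand, TMSOTf, iPr2NEt, Et2O, −20 °C), a substitution known for benzopyranyl acetals. This comes back at 13 without the diol and without the acid dehydration.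

Step 3.
- **What may go wrong:** facial discrimination may be weak and turnover slow with the alpha-branched enal.
- **Fallback:** it sets out from 5. A zinc Barbier reaction with propargyl bromide (Zn, THF, aqueous NH4Cl) gives the racemic alcohol F3. Lipase-catalysed acylation with vinyl acetate (Amano PS, MTBE) should take the R enantiomer to the R acetate F4 and leave the S alcohol. That alcohol is 8, where the route is rejoined.

Further compounds
F1 | step 7 | alkenyl pinacolboronate of 13, boron on the carbon next to the dihydrofuran and cis to the vinyl H | C/C=C(/C)C(=O)OC/C=C(/C)CC/C=C(\C)[C@H](C/C=C(/B2OC(C)(C)C(C)(C)O2)[C@H]1C=CC(C)(C)O1)OC(C)=O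
F2 | step 6 | 5,5-dimethyl-2,5-dihydrofuran-2-yl acetate | CC(=O)OC1C=CC(C)(C)O1
F3 | step 3 | racemic (2Z,6E)-8-hydroxy-3,7-dimethylundeca-2,6-dien-10-ynyl angelate | C/C=C(/C)C(=O)OC/C=C(/C)CC/C=C(\C)C(CC#C)O
F4 | step 3 | (2Z,6E,8R)-8-acetoxy-3,7-dimethylundeca-2,6-dien-10-ynyl angelate | C/C=C(/C)C(=O)OC/C=C(/C)CC/C=C(\C)[C@@H](CC#C)OC(C)=O
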